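## Structural features

The target is a trans-fused bicyclo[5.3.0]decane. A cyclopentane (C5, C7, C8, C9, C11) shares the C5–C7 bond with a cycloheptanone (C2, C3, C4, C5, C7, C14, C16), and C16 carries a two-carbon chain (C18–C19) ending at the β-carbon C20 of a butenolide. There are five stereocentres: the all-carbon quaternary C16 next to the methyl-bearing C2, the fully substituted carbinol C5 next to C7 at the ring fusion, and the C9 carbinol, which lies beyond the gem-dimethyl carbon C11 and is cis-1,3 to the C5 hydroxyl. The ring ketone C14 is wedged between C16 and C7, so C16, C14, C7, C5 and C11 form one continuous, crowded edge. The C5 hydroxyl and the C14 ketone form an aldol unit that can open by retro-aldol to a ten-membered ring, dehydrate towards C7 or epimerise at C7; the butenolide is sensitive to base, nucleophilic peroxide and hydride. The real difficulty is to set the C5/C7 pair, with trans fusion and an angular hydroxyl, in the right sense relative to the remote C2/C16 pair. The feature exploited is that C4 (on C5) and C14 (on C7) lie on opposite faces of the cyclopentane while the C5 oxygen lies on the face of C14. That is the pattern of an anti addition of an alkyl group migrating from boron (C4) and an alkenyl group delivered by palladium (C14) across the C5=C7 bond of a C5-borylated cyclopentene, followed by C–B oxidation with retention.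

## Logic of the disconnections

26 ⇒ 24. The C14=O bond is traced back to a C14=CH2 bond. The cut is placed last because the C5-hydroxy C14-ketone is the most fragile element of 26 and the methylene is what the key step delivers. The gain is an intermediate with no aldol unit and no second ketone. The forward step must cleave an isolated 1,1-disubstituted alkene with ozone and spare the conjugated butenolide alkene.

24 ⇒ 21 + 22. The C19–C20 bond is cut, which removes the whole heterocycle as 22 and leaves a primary iodide. The forward step is an sp3–sp2 coupling through 23 that must proceed beside a free secondary and a free tertiary hydroxyl. 21 comes from 20 by exchange of the C19–O bond for a C19–I bond, which must select the primary hydroxyl among three.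

20 ⇒ 18 (through 19). The C5–O bond is returned to a C5–B bond and the C9–H bond is removed, leaving a C9 ketone. Boron stays on C5 during the reduction so that it steers hydride to the opposite face before it becomes the hydroxyl. This removes one stereocentre and avoids a C5-hydroxy C9-ketone altogether. The forward steps need hydride attack anti to boron and oxidation of a hindered tertiary C–B bond with retention.

18 ⇒ 17. The C9 dioxolane and the C19 silyl ether are put back. Both must fall in one acidic operation without loss of the boronic ester or migration of the methylene.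

17 ⇒ 16 ⇒ 15 + 11. The C4–C5 and C7–C14 bonds are cut together. This opens the seven-membered ring, removes both ring-fusion stereocentres and leaves an achiral five-membered alkenyl metal and an acyclic chain carrying C2 and C16. The forward step must add C4 and C14 anti across C5=C7 within one molecule, choose one face of the alkene, and avoid direct transfer of the alkenyl group from boron to palladium.

15 ⇒ 14 ⇒ 13 ⇒ 12. The C5–Li bond is traced to a hydrazone, this to a ketone, and the ketone to a symmetrical dione whose other carbonyl is masked. The only α-hydrogens of 14 are on C7, so the alkenyllithium is regiodefined; the monoketalisation must stop after one carbonyl.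

11 ⇒ 10 ⇒ 8. The C4–B bond is cut back to the C3=C4 alkene and the C14–O(triflate) bond to the methyl ketone. The ketone has one enolisable position, so the triflate is regiodefined. The hydroboration must select the monosubstituted alkene over the enol triflate alkene.

8 ⇒ 7 ⇒ 6 ⇒ 5. The C3=C4 bond is cut to a C3 aldehyde, which comes from a C3 alcohol, and the bond from C14 to its methyl group is cut. This returns the chain to a five-membered lactone (O–C3–C2–C16–C14) in which C2 and C16 are ring atoms. The forward steps need a single addition of methyllithium and a methylenation that spares the ketone and the C2 stereocentre.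

5 ⇒ 3 ⇒ 1. The C16–C18 and C16–C17 bonds are cut. Both are made by enolate alkylation on the lactone, where the C2 methyl directs the second electrophile to the opposite face. The order (methyl first, chain second) fixes C16, and the only stereocentre that has to be bought is C2 of 1.

## Other disconnections considered

Alternative 1: The cut is at C16–C18 and C2–C3, made by a Diels–Alder reaction of the E enal A1 with the silyloxydiene A2 under a chiral oxazaborolidinium Lewis acid, giving the cyclohexene aldehyde A3. In its favour, the vicinal C2/C16 pair, quaternary carbon included, would come from achiral materials in one catalytic, stereospecific step with predictable regiochemistry. On this point it is the equal or the better of the lactone sequence 1 → 5, which needs an enantiopure starting material and a diastereoselective alkylation. Against it, the ring of A3 is not a ring of the target and must be cleaved, which leaves an acid at C4 and an aldehyde at C19 to be differentiated and adjusted. With the E geometry of A1 the C2 methyl ends cis to the oxymethyl group, so the formyl carbon must be deoxygenated to the C17 methyl while the oxymethyl carbon becomes C14. The cycloaddition is concerted and well understood, which is an advantage over step 10, but it solves only the chain: C5, C7 and the seven-membered ring still need a ring-forming step. In step count it would be longer than steps 1–7, and it could serve as a different source of 11 but not as a replacement for the key step.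

Alternative 2: The cut is at C5–C7, made by a transannular aldol of the ten-membered triketone A4, in which the C7 enolate of the C14 ketone adds to the C5 carbonyl to give the bicyclic ketol A5. In its favour, both rings, both ring-fusion stereocentres and the angular hydroxyl would arise in one metal-free step, and C14 and C9 would already be at the ketone level with no ozonolysis needed; in redox economy and in skeletal-bond economy of the key step it is the better plan. Against it, A4 is a ten-membered ring with two quaternary carbons whose synthesis would cost more steps than 11 and 14 together. The C4 enolate of the C5 ketone could add to C14 and close a different five-membered ring, and the 1,3-diketone across C11 invites retro-Claisen cleavage. The aldol is reversible, so the trans fusion would rest on thermodynamic preference and on the conformation of A4, whereas the anti addition of step 10 is kinetically stereospecific. Both plans leave the sense of C5/C7 relative to C2/C16 to an element outside the reacting centres (ring conformation there, a chiral ligand here), so on that point they are equal.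

Alternative 3: The cut is at C14–C16, made by turning the allylic bromide of A6 into an allylchromium species with cathodically regenerated CrCl2; this adds through C16 to the C14 aldehyde to give the bicyclic homoallylic alcohol A7. In its favour, the reaction class (allylchromium addition to an aldehyde) is established, which is a clear advantage over step 10. The C5 and C9 oxygens would be carried in protected form from a cyclopentane building block, so no late reduction is needed, and the C16 vinyl group is a direct handle for the butenolide; the endgame would be equal or shorter. Against it, the quaternary centre C16 would be made late, in a seven-membered ring closure, with its configuration depending on the allyl geometry and on the ring transition state, whereas the chosen plan sets C16 early on a rigid lactone. The aldehyde of A6 has a β-silyloxy group at C5 and an epimerisable α-carbon C7, so elimination and epimerisation threaten before cyclisation, and the C2 centre has to be joined stereoselectively to an enantiopure cyclopentane first. Overall the steps saved at the end would be spent at the front.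

Key step: step 10

Remark on the structures: in 16 and 17 the descriptors at C2 (R) and C16 (S), the trans ring fusion and the cis relation of boron to C14 agree with 26 when traced atom by atom, so both are used unchanged. The cyclopentene is kept achiral (ketal at C9) so that no substrate element opposes the chiral ligand.

Remark on the chemistry: 1 is taken to be a catalogue compound.

Remark on the chemistry: the (Sp,Sp) antipode of the ferrocenyl bisphosphine is assumed to select the face of C7 required for 17; if the sense of induction is the opposite, the (Rp,Rp) antipode is used with no other change.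

## Route

Step 1
Reactants: 1 (S)-4-methyldihydrofuran-2(3H)-one
Product: 3 (3S,4S)-3,4-dimethyldihydrofuran-2(3H)-one (trans; any cis epimer is carried along), via lithium enolate 2 (not isolated)
Conditions: LiN(iPr)2, THF, −78 °C; MeI, −78 → −40 °C
Reagents that add atoms: iodomethane (CI)
Why: Kinetic lithium enolate alkylation of a γ-butyrolactone; the methyl group should enter anti to the C2 methyl, but this centre is planarised again in step 2, so its configuration is of no consequence.

Step 2
Reactants: 3 (3S,4S)-3,4-dimethyldihydrofuran-2(3H)-one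
Product: 5 (3S,4S)-3-{2-[(tert-butyldimethylsilyl)oxy]ethyl}-3,4-dimethyldihydrofuran-2(3H)-one, via lithium enolate 4 (not isolated)
Conditions: LiN(iPr)2, THF, −78 °C; tert-butyl(2-iodoethoxy)dimethylsilane, DMPU, −78 → −20 °C
Reagents that add atoms: tert-butyl(2-iodoethoxy)dimethylsilane (CC(C)(C)[Si](C)(C)OCCI)
Why: Second enolate alkylation on the lactone template: the primary iodide should attack the tetrasubstituted enolate on the face opposite the adjacent C2 methyl, which sets quaternary C16 with the C17 methyl cis and the C18 chain trans to C1. DMPU raises the reactivity towards the β-oxygenated iodide.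

Step 3
Reactants: 5 (3S,4S)-3-{2-[(tert-butyldimethylsilyl)oxy]ethyl}-3,4-dimethyldihydrofuran-2(3H)-one
Product: 6 (3S,4S)-3-{2-[(tert-butyldimethylsilyl)oxy]ethyl}-5-hydroxy-3,4-dimethylpentan-2-one (in equilibrium with its cyclic hemiketal)
Conditions: MeLi (1.05 equiv), THF, −78 °C; aq. NH4Cl
Reagents that add atoms: methyllithium ([Li]C)
Why: Mono-addition of methyllithium to a lactone: the tetrahedral lithium alkoxide is stable at −78 °C and shielded by the α-quaternary centre, so a second addition should not occur. Collapse on work-up gives the methyl ketone at C14 and frees the C3 hydroxyl.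

Step 4
Reactants: 6 (3S,4S)-3-{2-[(tert-butyldimethylsilyl)oxy]ethyl}-5-hydroxy-3,4-dimethylpentan-2-one
Product: 7 (2S,3S)-3-{2-[(tert-butyldimethylsilyl)oxy]ethyl}-2,3-dimethyl-4-oxopentanal
Conditions: Dess–Martin periodinane, CH2Cl2, 0 °C → rt; crude product used directly
Reagents that add atoms: none
Why: Dess–Martin oxidation of the primary alcohol, which drains the open hydroxy ketone from the hemiketal equilibrium. The mild, non-basic conditions should leave the α-stereocentre C2 untouched.

Step 5
Reactants: 7 (2S,3S)-3-{2-[(tert-butyldimethylsilyl)oxy]ethyl}-2,3-dimethyl-4-oxopentanal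
Product: 8 (3S,4R)-3-{2-[(tert-butyldimethylsilyl)oxy]ethyl}-3,4-dimethylhex-5-en-2-one
Conditions: Ph3PCH3Br, KN(SiMe3)2, THF, 0 °C; then 7, −78 → 0 °C
Reagents that add atoms: methyltriphenylphosphonium bromide (C[P+](c1ccccc1)(c1ccccc1)c1ccccc1.[Br-])
Why: Wittig methylenation; the unstabilised ylide adds to the aldehyde far faster than to the neopentyl-type methyl ketone. At low temperature addition should outrun enolisation of either carbonyl, so C2 is not epimerised.

Step 6
Reactants: 8 (3S,4R)-3-{2-[(tert-butyldimethylsilyl)oxy]ethyl}-3,4-dimethylhex-5-en-2-one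
Product: 10 (3S,4R)-3-{2-[(tert-butyldimethylsilyl)oxy]ethyl}-3,4-dimethylhexa-1,5-dien-2-yl trifluoromethanesulfonate, via potassium enolate 9 (not isolated)
Conditions: KN(SiMe3)2, THF, −78 °C; PhNTf2, −78 → 0 °C
Reagents that add atoms: N-phenylbis(trifluoromethanesulfonimide) (O=S(=O)(N(c1ccccc1)S(=O)(=O)C(F)(F)F)C(F)(F)F)
Why: Regiodefined enol triflate formation: the methyl group is the only enolisable position of the ketone, the other α-carbon being quaternary C16. The potassium enolate is O-sulfonylated by the triflimide.

Step 7
Reactants: 10 (3S,4R)-3-{2-[(tert-butyldimethylsilyl)oxy]ethyl}-3,4-dimethylhexa-1,5-dien-2-yl trifluoromethanesulfonate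
Product: 11 (3S,4R)-3-{2-[(tert-butyldimethylsilyl)oxy]ethyl}-3,4-dimethyl-6-(4,4,5,5-tetramethyl-1,3,2-dioxaborolan-2-yl)hex-1-en-2-yl trifluoromethanesulfonate
Conditions: pinacolborane (1.2 equiv), [Ir(cod)Cl]2 (1.5 mol%), dppm (3 mol%), CH2Cl2, rt
Reagents that add atoms: pinacolborane (CC1(C)OBOC1(C)C)
Why: Iridium-catalysed anti-Markovnikov hydroboration of the monosubstituted alkene; the hindered, electron-poor enol triflate alkene should not take part. Installing boron after the triflation keeps the boronic ester away from strong base.

Step 8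
Reactants: 12 2,2-dimethylcyclopentane-1,3-dione
Product: 13 6,6-dimethyl-1,4-dioxaspiro[4.4]nonan-7-one
Conditions: ethane-1,2-diol (1.05 equiv), p-TsOH·H2O (cat.), toluene, reflux, Dean–Stark
Reagents that add atoms: ethane-1,2-diol (OCCO)
Why: Acid-catalysed monoketalisation with azeotropic removal of water; the second carbonyl is slowed by the gem-dimethyl group and the new dioxolane, so one equivalent of diol should stop at the monoketal. The ketal masks C9 and keeps the ring achiral.

Step 9
Reactants: 13 6,6-dimethyl-1,4-dioxaspiro[4.4]nonan-7-one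
Product: 14 (E)-N′-(6,6-dimethyl-1,4-dioxaspiro[4.4]nonan-7-ylidene)-2,4,6-tri(propan-2-yl)benzenesulfonohydrazide
Conditions: 2,4,6-tri(propan-2-yl)benzenesulfonohydrazide, THF, rt
Reagents that add atoms: 2,4,6-tri(propan-2-yl)benzenesulfonohydrazide (CC(C)c1cc(C(C)C)c(S(=O)(=O)NN)c(C(C)C)c1)
Why: Condensation of the remaining ketone with the arenesulfonyl hydrazide gives the substrate for the Shapiro reaction. The only α-hydrogens are on C7, so the later alkenyllithium is regiodefined.

Step 10
Reactants: 14 (E)-N′-(6,6-dimethyl-1,4-dioxaspiro[4.4]nonan-7-ylidene)-2,4,6-tri(propan-2-yl)benzenesulfonohydrazide; 11 (3S,4R)-3-{2-[(tert-butyldimethylsilyl)oxy]ethyl}-3,4-dimethyl-6-(4,4,5,5-tetramethyl-1,3,2-dioxaborolan-2-yl)hex-1-en-2-yl trifluoromethanesulfonate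
Product: 17 ethylene ketal of (3aS,5S,6R,8aR)-5-{2-[(tert-butyldimethylsilyl)oxy]ethyl}-1,1,5,6-tetramethyl-4-methylidene-8a-(4,4,5,5-tetramethyl-1,3,2-dioxaborolan-2-yl)octahydroazulen-2(1H)-one (trans-fused; boron on the face of the methylene-bearing carbon), via cyclopentenyllithium 15 (not isolated), via lithium boronate complex 16 (not isolated)
Conditions: 14 (1.05 equiv), n-BuLi (2.1 equiv), THF, −78 → 0 °C; −78 °C, then 11, −78 → 0 °C; then Pd(OAc)2 (5 mol%), (Sp,Sp)-MandyPhos [(αR,αR)-2,2′-bis(α-dimethylaminobenzyl)-(Sp,Sp)-1,1′-bis(diphenylphosphino)ferrocene] (6 mol%), THF (0.01 mol/L), 45 °C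
Reagents that add atoms: none
Why: Proposed new method: oxidative addition of zerovalent palladium into the C14 enol triflate gives a cationic alkenyl complex of divalent palladium that binds the electron-rich C5=C7 alkene of the four-coordinate boronate; C4 then migrates from boron to C5 on the face opposite palladium, and C–C reductive elimination joins C7 to C14 and returns zerovalent palladium. The closest known reaction type is the intermolecular palladium-catalysed conjunctive cross-coupling of alkenylboron ate complexes with alkenyl triflates, here applied to a tethered triflate and a trisubstituted cyclic alkenyl boronate. The seven-membered ring closes in an endo sense with respect to the alkene (C5 and C7 both become ring atoms), through a nine-membered π-chelate that contracts to an eight-membered palladacycle on migration and to the carbocycle on reductive elimination. The relative configuration of C5 and C7 is fixed by the anti course of the metallate shift, which makes the ring trans-fused and leaves boron cis to C14. Their configuration relative to C2 and C16 is set by the chiral bisphosphine, since the tether bias is expected to be weak and the cyclopentene is achiral. The step needs the shift to outrun transfer of the cyclopentenyl group to palladium and β-hydride elimination towards C8; the pinacol-ligated, α-branched four-coordinate boron, the halide-free triflate system (Shapiro-derived alkenyllithium) and the wide-bite-angle ligand favour this, and high dilution suppresses intermolecular coupling. At −78 °C the alkenyllithium should add to boron faster than it attacks the hindered triflate.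

Step 11
Reactants: 17 ethylene ketal of (3aS,5S,6R,8aR)-5-{2-[(tert-butyldimethylsilyl)oxy]ethyl}-1,1,5,6-tetramethyl-4-methylidene-8a-(4,4,5,5-tetramethyl-1,3,2-dioxaborolan-2-yl)octahydroazulen-2(1H)-one
Product: 18 (3aS,5S,6R,8aR)-5-(2-hydroxyethyl)-1,1,5,6-tetramethyl-4-methylidene-8a-(4,4,5,5-tetramethyl-1,3,2-dioxaborolan-2-yl)octahydroazulen-2(1H)-one
Conditions: 1 N HCl, THF, rt
Reagents that add atoms: water (O)
Why: Aqueous acid hydrolyses the dioxolane to the C9 ketone and cleaves the primary silyl ether in one operation. The hindered tertiary pinacol boronate and the unactivated methylene should be inert to dilute acid at room temperature.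

Step 12
Reactants: 18 (3aS,5S,6R,8aR)-5-(2-hydroxyethyl)-1,1,5,6-tetramethyl-4-methylidene-8a-(4,4,5,5-tetramethyl-1,3,2-dioxaborolan-2-yl)octahydroazulen-2(1H)-one
Product: 20 (2R,3aR,5S,6R,8aS)-5-(2-hydroxyethyl)-1,1,5,6-tetramethyl-4-methylideneoctahydroazulene-2,8a(1H)-diol, via boronate diol 19 (not isolated)
Conditions: NaBH4, MeOH/THF, −20 → 0 °C; then aq. NaOH, 30% H2O2, 0 °C → rt
Reagents that add atoms: hydrogen peroxide (OO)
Why: Borohydride reduction under steric approach control: the angular boronate on C5 is axial on one face of the cyclopentanone and 1,3 to C9, so hydride should enter from the face of C4 and leave the C9 hydroxyl cis to boron (C9 R). Alkaline peroxide then oxidises the C–B bond with retention, which gives the cis-1,3-diol.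

Step 13
Reactants: 20 (2R,3aR,5S,6R,8aS)-5-(2-hydroxyethyl)-1,1,5,6-tetramethyl-4-methylideneoctahydroazulene-2,8a(1H)-diol
Product: 21 (2R,3aR,5S,6R,8aS)-5-(2-iodoethyl)-1,1,5,6-tetramethyl-4-methylideneoctahydroazulene-2,8a(1H)-diol
Conditions: I2, PPh3, imidazole, CH2Cl2, 0 °C
Reagents that add atoms: iodine (II)
Why: Appel-type iodination, which should select the primary alcohol over the neopentyl secondary and the tertiary hydroxyl.

Step 14
Reactants: 21 (2R,3aR,5S,6R,8aS)-5-(2-iodoethyl)-1,1,5,6-tetramethyl-4-methylideneoctahydroazulene-2,8a(1H)-diol; 22 4-bromofuran-2(5H)-one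
Product: 24 4-{2-[(2R,3aR,5S,6R,8aS)-2,8a-dihydroxy-1,1,5,6-tetramethyl-4-methylidenedecahydroazulen-5-yl]ethyl}furan-2(5H)-one, via alkylzinc iodide 23 (not isolated)
Conditions: Zn dust (I2-activated), DMA, rt; solution decanted from excess Zn; then 22, Pd(OAc)2 (5 mol%), SPhos (10 mol%), THF, rt
Reagents that add atoms: none
Why: Negishi coupling: zinc inserts into the primary C–I bond and the alkylzinc iodide is coupled with the activated alkenyl bromide under palladium catalysis, the bulky biarylphosphine favouring reductive elimination over β-hydride elimination. Alkylzinc halides are protonated only slowly by hindered alcohols and tolerate the lactone.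

Step 15
Reactants: 24 4-{2-[(2R,3aR,5S,6R,8aS)-2,8a-dihydroxy-1,1,5,6-tetramethyl-4-methylidenedecahydroazulen-5-yl]ethyl}furan-2(5H)-one
Product: 26 (2R,3aS,5S,6R,8aS)-2,8a-dihydroxy-1,1,5,6-tetramethyl-5-[2-(5-oxo-2,5-dihydrofuran-3-yl)ethyl]octahydroazulen-4(1H)-one (CNP0077405.1), via ozonide 25 (not isolated)
Conditions: O3, CH2Cl2, −78 °C (Sudan Red 7B as end-point indicator); then PPh3, −78 °C → rt
Reagents that add atoms: ozone ([O-][O+]=O)
Why: Ozonolysis with reductive work-up; the electron-rich 1,1-disubstituted alkene should react with ozone much faster than the conjugated, electron-poor butenolide alkene. The neutral, cold conditions spare the aldol unit, which is unveiled only now.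

## Compound list

1 | (S)-4-methyldihydrofuran-2(3H)-one | C[C@@H]1COC(=O)C1 | starting material
2 | lithium (S)-4-methyl-4,5-dihydrofuran-2-olate (lithium enolate of 1) | C[C@@H]1COC(O[Li])=C1 | intermediate
3 | (3S,4S)-3,4-dimethyldihydrofuran-2(3H)-one | C[C@@H]1COC(=O)[C@H]1C | intermediate
4 | lithium (S)-3,4-dimethyl-4,5-dihydrofuran-2-olate (lithium enolate of 3) | C[C@@H]1COC(O[Li])=C1C | intermediate
5 | (3S,4S)-3-{2-[(tert-butyldimethylsilyl)oxy]ethyl}-3,4-dimethyldihydrofuran-2(3H)-one | C[C@@H]1COC(=O)[C@@]1(C)CCO[Si](C)(C)C(C)(C)C | intermediate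
6 | (3S,4S)-3-{2-[(tert-butyldimethylsilyl)oxy]ethyl}-5-hydroxy-3,4-dimethylpentan-2-one | C[C@H](CO)[C@](C)(CCO[Si](C)(C)C(C)(C)C)C(C)=O | intermediate
7 | (2S,3S)-3-{2-[(tert-butyldimethylsilyl)oxy]ethyl}-2,3-dimethyl-4-oxopentanal | C[C@H](C=O)[C@](C)(CCO[Si](C)(C)C(C)(C)C)C(C)=O | intermediate
8 | (3S,4R)-3-{2-[(tert-butyldimethylsilyl)oxy]ethyl}-3,4-dimethylhex-5-en-2-one | C[C@H](C=C)[C@](C)(CCO[Si](C)(C)C(C)(C)C)C(C)=O | intermediate
9 | potassium (3S,4R)-3-{2-[(tert-butyldimethylsilyl)oxy]ethyl}-3,4-dimethylhexa-1,5-dien-2-olate (potassium enolate of 8) | C[C@H](C=C)[C@](C)(CCO[Si](C)(C)C(C)(C)C)C(=C)O[K] | intermediate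
10 | (3S,4R)-3-{2-[(tert-butyldimethylsilyl)oxy]ethyl}-3,4-dimethylhexa-1,5-dien-2-yl trifluoromethanesulfonate | C[C@H](C=C)[C@](C)(CCO[Si](C)(C)C(C)(C)C)C(=C)OS(=O)(=O)C(F)(F)F | intermediate
11 | (3S,4R)-3-{2-[(tert-butyldimethylsilyl)oxy]ethyl}-3,4-dimethyl-6-(4,4,5,5-tetramethyl-1,3,2-dioxaborolan-2-yl)hex-1-en-2-yl trifluoromethanesulfonate | C[C@H](CCB1OC(C)(C)C(C)(C)O1)[C@](C)(CCO[Si](C)(C)C(C)(C)C)C(=C)OS(=O)(=O)C(F)(F)F | intermediate
12 | 2,2-dimethylcyclopentane-1,3-dione | CC1(C)C(=O)CCC1=O | starting material
13 | 6,6-dimethyl-1,4-dioxaspiro[4.4]nonan-7-one | CC1(C)C(=O)CCC12OCCO2 | intermediate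
14 | (E)-N′-(6,6-dimethyl-1,4-dioxaspiro[4.4]nonan-7-ylidene)-2,4,6-tri(propan-2-yl)benzenesulfonohydrazide | CC(C)c1cc(C(C)C)c(S(=O)(=O)N/N=C2/C(C)(C)C3(OCCO3)CC2)c(C(C)C)c1 | intermediate
15 | (6,6-dimethyl-1,4-dioxaspiro[4.4]non-7-en-7-yl)lithium | [Li]C1=CCC2(OCCO2)C1(C)C | intermediate
16 | lithium 2-(6,6-dimethyl-1,4-dioxaspiro[4.4]non-7-en-7-yl)-2-[(3R,4S)-4-{2-[(tert-butyldimethylsilyl)oxy]ethyl}-3,4-dimethyl-5-{[(trifluoromethyl)sulfonyl]oxy}hex-5-en-1-yl]-4,4,5,5-tetramethyl-1,3,2-dioxaborolan-2-uide | [Li+].C[C@H](CC[B-]1(OC(C)(C)C(C)(C)O1)C1=CCC2(OCCO2)C1(C)C)[C@](C)(CCO[Si](C)(C)C(C)(C)C)C(=C)OS(=O)(=O)C(F)(F)F | intermediate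
17 | ethylene ketal of (3aS,5S,6R,8aR)-5-{2-[(tert-butyldimethylsilyl)oxy]ethyl}-1,1,5,6-tetramethyl-4-methylidene-8a-(4,4,5,5-tetramethyl-1,3,2-dioxaborolan-2-yl)octahydroazulen-2(1H)-one | C[C@@H]1CC[C@]2(B3OC(C)(C)C(C)(C)O3)[C@H](CC3(OCCO3)C2(C)C)C(=C)[C@@]1(C)CCO[Si](C)(C)C(C)(C)C | intermediate
18 | (3aS,5S,6R,8aR)-5-(2-hydroxyethyl)-1,1,5,6-tetramethyl-4-methylidene-8a-(4,4,5,5-tetramethyl-1,3,2-dioxaborolan-2-yl)octahydroazulen-2(1H)-one | C[C@@H]1CC[C@]2(B3OC(C)(C)C(C)(C)O3)[C@H](CC(=O)C2(C)C)C(=C)[C@@]1(C)CCO | intermediate
19 | (2R,3aS,5S,6R,8aR)-5-(2-hydroxyethyl)-1,1,5,6-tetramethyl-4-methylidene-8a-(4,4,5,5-tetramethyl-1,3,2-dioxaborolan-2-yl)decahydroazulen-2-ol | C[C@@H]1CC[C@]2(B3OC(C)(C)C(C)(C)O3)[C@H](C[C@@H](O)C2(C)C)C(=C)[C@@]1(C)CCO | intermediate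
20 | (2R,3aR,5S,6R,8aS)-5-(2-hydroxyethyl)-1,1,5,6-tetramethyl-4-methylideneoctahydroazulene-2,8a(1H)-diol | C[C@@H]1CC[C@]2(O)[C@H](C[C@@H](O)C2(C)C)C(=C)[C@@]1(C)CCO | intermediate
21 | (2R,3aR,5S,6R,8aS)-5-(2-iodoethyl)-1,1,5,6-tetramethyl-4-methylideneoctahydroazulene-2,8a(1H)-diol | C[C@@H]1CC[C@]2(O)[C@H](C[C@@H](O)C2(C)C)C(=C)[C@@]1(C)CCI | intermediate
22 | 4-bromofuran-2(5H)-one | O=C1OCC(Br)=C1 | starting material
23 | {2-[(2R,3aR,5S,6R,8aS)-2,8a-dihydroxy-1,1,5,6-tetramethyl-4-methylidenedecahydroazulen-5-yl]ethyl}(iodo)zinc | C[C@@H]1CC[C@]2(O)[C@H](C[C@@H](O)C2(C)C)C(=C)[C@@]1(C)CC[Zn]I | intermediate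
24 | 4-{2-[(2R,3aR,5S,6R,8aS)-2,8a-dihydroxy-1,1,5,6-tetramethyl-4-methylidenedecahydroazulen-5-yl]ethyl}furan-2(5H)-one | C[C@@H]1CC[C@]2(O)[C@H](C[C@@H](O)C2(C)C)C(=C)[C@@]1(C)CCC1=CC(=O)OC1 | intermediate
25 | secondary ozonide of 24 (spiro-1,2,4-trioxolane at the former methylene-bearing ring carbon) | C[C@@H]1CC[C@]2(O)[C@H](C[C@@H](O)C2(C)C)C3(OOCO3)[C@@]1(C)CCC1=CC(=O)OC1 | intermediate
26 | (2R,3aS,5S,6R,8aS)-2,8a-dihydroxy-1,1,5,6-tetramethyl-5-[2-(5-oxo-2,5-dihydrofuran-3-yl)ethyl]octahydroazulen-4(1H)-one | C[C@@H]1CC[C@]2(O)[C@H](C[C@@H](O)C2(C)C)C(=O)[C@@]1(C)CCC1=CC(=O)OC1 | target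

## Step count and least certain steps

Total step count: 15. Longest linear sequence: 13 (steps 1–7 and 10–15); steps 8 and 9 form the short branch.

Step 10. The most likely failures are three. The cyclopentenyl group may pass directly from boron to palladium (a Suzuki-type coupling with C14), because the alkene is β-substituted and the migration terminus C5 lies next to the quaternary C11. β-Hydride elimination towards C8 may follow the shift. The alkene faces may be poorly differentiated, since only the ligand differentiates them. The arenesulfinate left by the Shapiro reaction may also slow the catalyst. The fallback uses known reactions, sets out from 10 and 13 and returns at 20. The lithium enolate of 13 (LiN(SiMe3)2) is α-alkenylated with 10 under palladium catalysis (Pd2(dba)3, bulky biarylphosphine) to the α-alkenyl ketone F1, formed as both C7 epimers because the achiral enolate is not controlled by the chain. CH2=CHMgBr with CeCl3 adds to the C5 carbonyl anti to the alkenyl substituent to give the vinyl carbinol F2, at which stage the isomer with the needed C5/C7 configuration is separated. Ring-closing metathesis with the second-generation Grubbs catalyst joins the two monosubstituted vinyl groups to the cycloheptene F3. Diimide, generated from 2-nitrobenzenesulfonohydrazide, saturates the ring alkene in preference to the hindered methylene to give the tertiary alcohol F4. Aqueous HCl removes ketal and silyl ether to give the keto diol F5, and NaBH4, attacking opposite the angular hydroxyl, delivers 20. This fallback gives up control of C5/C7 relative to the chain.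

Step 2. The tetrasubstituted enolate may react sluggishly with the β-silyloxy iodide, so that proton transfer and elimination of the electrophile compete, and the anti selectivity may erode with a slim electrophile. The fallback sets out from 3 and returns at 5. Alkylation with allyl bromide, a more reactive and more face-selective electrophile, gives the allyl lactone F6. Ozonolysis with NaBH4 work-up gives the hydroxyethyl lactone F7, which is silylated at once (TBSCl, imidazole) to 5 before translactonisation can set in.

Step 12. Hydride may be delivered in part from the boron-bearing face (poor facial selectivity), or oxidation of the very hindered tertiary boronate may stall. The fallback sets out from 18 and returns at 19 and 20, and replaces substrate control by reagent control without a new compound (F0). Reduction with (S)-2-methyl-CBS-oxazaborolidine and BH3·SMe2 treats C11 as the large and C8 as the small flank of the ketone and should give the C9 R carbinol whatever the ring bias, after which the oxidation is run as before.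

Step 14. The organozinc may be protonated by the two free hydroxyl groups during its formation, and residual zinc may reduce the bromobutenolide. The fallback sets out from 21 and returns at 24. Et3SiOTf and 2,6-lutidine give the bis(triethylsilyl) ether F8; zinc insertion and the same palladium-catalysed coupling with 22 give the protected butenolide F9; HF·pyridine in THF removes both silyl groups to give 24.

Step 15. Ozone may over-oxidise by attacking the butenolide alkene, and the aldol unit may open or dehydrate during work-up. The fallback sets out from 20 and returns at 26. The methylene is cleaved at the triol stage, where no second alkene is present (O3, then PPh3), to give the keto triol F10. Appel iodination gives the keto iodide F11, and zinc insertion followed by palladium-catalysed coupling with 22 under the neutral conditions of step 14 gives 26 directly.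

## Further compounds

F1 | step 10 | (8R)-8-[(3S,4R)-3-{2-[(tert-butyldimethylsilyl)oxy]ethyl}-3,4-dimethylhexa-1,5-dien-2-yl]-6,6-dimethyl-1,4-dioxaspiro[4.4]nonan-7-one (needed epimer) | C[C@H](C=C)[C@](C)(CCO[Si](C)(C)C(C)(C)C)C(=C)[C@H]1CC2(OCCO2)C(C)(C)C1=O
F2 | step 10 | 7-ethenyl-8-[(3S,4R)-3-{2-[(tert-butyldimethylsilyl)oxy]ethyl}-3,4-dimethylhexa-1,5-dien-2-yl]-6,6-dimethyl-1,4-dioxaspiro[4.4]nonan-7-ol (vinyl trans to the dienyl group) | C[C@H](C=C)[C@](C)(CCO[Si](C)(C)C(C)(C)C)C(=C)[C@H]1CC2(OCCO2)C(C)(C)[C@]1(O)C=C
F3 | step 10 | ethylene ketal of 5-{2-[(tert-butyldimethylsilyl)oxy]ethyl}-8a-hydroxy-1,1,5,6-tetramethyl-4-methylidene-3,3a,4,5,6,8a-hexahydroazulen-2(1H)-one (trans-fused; ring alkene between C7 and C8 of the hydroazulene) | C[C@@H]1/C=C\[C@]2(O)[C@H](CC3(OCCO3)C2(C)C)C(=C)[C@@]1(C)CCO[Si](C)(C)C(C)(C)C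
F4 | step 10 | ethylene ketal of (3aR,5S,6R,8aS)-5-{2-[(tert-butyldimethylsilyl)oxy]ethyl}-8a-hydroxy-1,1,5,6-tetramethyl-4-methylideneoctahydroazulen-2(1H)-one | C[C@@H]1CC[C@]2(O)[C@H](CC3(OCCO3)C2(C)C)C(=C)[C@@]1(C)CCO[Si](C)(C)C(C)(C)C
F5 | step 10 | (3aR,5S,6R,8aS)-8a-hydroxy-5-(2-hydroxyethyl)-1,1,5,6-tetramethyl-4-methylideneoctahydroazulen-2(1H)-one | C[C@@H]1CC[C@]2(O)[C@H](CC(=O)C2(C)C)C(=C)[C@@]1(C)CCO
F6 | step 2 | (3S,4S)-3,4-dimethyl-3-(prop-2-en-1-yl)dihydrofuran-2(3H)-one | C[C@@H]1COC(=O)[C@@]1(C)CC=C
F7 | step 2 | (3S,4S)-3-(2-hydroxyethyl)-3,4-dimethyldihydrofuran-2(3H)-one | C[C@@H]1COC(=O)[C@@]1(C)CCO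
F0 | step 12 | none | none
F8 | step 14 | bis(triethylsilyl) ether of 21 | C[C@@H]1CC[C@]2(O[Si](CC)(CC)CC)[C@H](C[C@@H](O[Si](CC)(CC)CC)C2(C)C)C(=C)[C@@]1(C)CCI
F9 | step 14 | bis(triethylsilyl) ether of 24 | C[C@@H]1CC[C@]2(O[Si](CC)(CC)CC)[C@H](C[C@@H](O[Si](CC)(CC)CC)C2(C)C)C(=C)[C@@]1(C)CCC1=CC(=O)OC1
F10 | step 15 | (2R,3aS,5S,6R,8aS)-2,8a-dihydroxy-5-(2-hydroxyethyl)-1,1,5,6-tetramethyloctahydroazulen-4(1H)-one | C[C@@H]1CC[C@]2(O)[C@H](C[C@@H](O)C2(C)C)C(=O)[C@@]1(C)CCO
F11 | step 15 | (2R,3aS,5S,6R,8aS)-2,8a-dihydroxy-5-(2-iodoethyl)-1,1,5,6-tetramethyloctahydroazulen-4(1H)-one | C[C@@H]1CC[C@]2(O)[C@H](C[C@@H](O)C2(C)C)C(=O)[C@@]1(C)CCI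
A1 | alternative 1 | (E)-2-{[(4-methoxybenzyl)oxy]methyl}but-2-enal | C/C=C(/C=O)COCc1ccc(OC)cc1
A2 | alternative 1 | 2-(trimethylsilyloxy)buta-1,3-diene | C=CC(=C)O[Si](C)(C)C
A3 | alternative 1 | (1R,6R)-1-{[(4-methoxybenzyl)oxy]methyl}-6-methyl-4-(trimethylsilyloxy)cyclohex-3-ene-1-carbaldehyde | C[C@@H]1CC(O[Si](C)(C)C)=CC[C@]1(C=O)COCc1ccc(OC)cc1
A4 | alternative 2 | (7S,8R)-7-{2-[(tert-butyldimethylsilyl)oxy]ethyl}-2,2,7,8-tetramethylcyclodecane-1,3,6-trione | C[C@@H]1CCC(=O)C(C)(C)C(=O)CCC(=O)[C@@]1(C)CCO[Si](C)(C)C(C)(C)C
A5 | alternative 2 | (3aS,5S,6R,8aS)-5-{2-[(tert-butyldimethylsilyl)oxy]ethyl}-8a-hydroxy-1,1,5,6-tetramethylhexahydroazulene-2,4(1H,3H)-dione | C[C@@H]1CC[C@]2(O)[C@H](CC(=O)C2(C)C)C(=O)[C@@]1(C)CCO[Si](C)(C)C(C)(C)C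
A6 | alternative 3 | (1S,2S,4R)-2-[(3R,4E)-6-bromo-3,4-dimethylhex-4-en-1-yl]-4-[(tert-butyldimethylsilyl)oxy]-3,3-dimethyl-2-[(triethylsilyl)oxy]cyclopentane-1-carbaldehyde | C[C@H](CC[C@]1(O[Si](CC)(CC)CC)[C@H](C[C@@H](O[Si](C)(C)C(C)(C)C)C1(C)C)C=O)/C(C)=C/CBr
A7 | alternative 3 | 2-[(tert-butyldimethylsilyl)oxy]-5-ethenyl-1,1,5,6-tetramethyl-8a-[(triethylsilyl)oxy]decahydroazulen-4-ol (trans-fused; configuration as in the SMILES) | C[C@@H]1CC[C@]2(O[Si](CC)(CC)CC)[C@H](C[C@@H](O[Si](C)(C)C(C)(C)C)C2(C)C)[C@H](O)[C@@]1(C)C=C
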